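The numbers in the tables are calculated for substances that don't exist, and the scatter is random.

Late in the zeta run, at 120 s, 85 % of the charged J is still solid. Solid J dissolves, the dissolved J meets L, and that gives X. Carried forward, this straight loss would make the solid last 800 s: this is the emptying time, the lifetime of the charge at the rate read off, and it carries the scatter of 1.5 percentage points.

the same everywhere: J 1.5 M
- delta: L 0.98 equiv; the very flask that is asked about, followed so far
- zeta: L 2 equiv; run made earlier
- flask: L 0.980 equiv; time 2.0 min

| run | time / s | X / % | J / % |
|---|---|---|---|
| delta | 10.0 | 0 | 100 |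
| delta | 15.0 | 0 | 98 |
| delta | 25.0 | 1 | 97 |
| zeta | 10.0 | 3 | 99 |
| zeta | 25.0 | 0 | 96 |
| zeta | 40.0 | 4 | 95 |
| zeta | 60.0 | 8 | 95 |
| zeta | 90.0 | 12 | 89 |
| zeta | 120 | 8 | 85 |

(each reading ± 1.5 percentage points)

- X at 2.0 min, in percent of the J charged
- the change that raises the amount of X at 2.0 min, in percent of the J charged most ("none" if none brings more than 2 percentage points) (autumn / summer / noon / none)
- amount of X at 2.0 min, in percent of the J charged, after summer

- autumn: doubling the amount of L, all else as stated
- summer: doubling the dissolution coefficient of J, all else as stated
- noon: doubling the solubility of J, all else as stated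

At 2.0 min your flask has used 15.0 % of that lifetime, so a first guess is that much J gone and that much X. But zeta held twice the L. The delta run answers for the solid: the emptying time puts J at 96.9 % at 25.0 s, and the reading is 97 %.

X trails, though. Zeta's last two readings average 10.0 %, which leaves 5.00 % dissolved, a lag of 40.0 s. That is shorter than the emptying time, so I take dissolving as the rate-limiting step in zeta. With about half the L, the flask's lag should be 81.6 s, which gives 4.80 % of X. But 2.0 min is 1.47 lags, so I reckon the dissolved pool as still filling, and the correction lifts my figure to 7.14 %. In this reckoning, doubling the supply gives 14.3 %, while doubling L gives 10.2 %, less than the supply change. My reckoning counts summer and noon alike, each as a doubled supply, so it does not choose between them.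

The forecast, a little above my figure, says 8 %, noon as the best change and 14 % after summer, reading “supply from the solid as the main limit”.

The flask gives 10.4 % of X; noon is best, adding 8.9 points, and summer gives 17.4 %.

    D + L ⇌ X + E (K = 1.40, k = 0.0260 M⁻¹ s⁻¹)
    J ⇌ D, rate k2*(cs2 - [D]) while solid is left; crystals form when [D] > cs2 (solubility = 0.310 M, k = 0.00650 s⁻¹)

At 2.0 min this flask still holds 85.9 % of its J as solid and 89.4 % of its L, with 3.68 % standing as D, the dissolved J. The emptying time said 15.0 % of J gone, and 14.1 % is. For the neighbour flask read at 3.0 min it says 22.5 % gone, and that flask holds 79.5 % of its J as solid, with X at 15.7 %.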